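**Retrosynthetic overview**
1. Target 25 ⇐ 24 (double O‑demethylation) ⇐ 23 (prenylation of the C1 bridgehead enolate) ⇐ 21 (C3 lithiation/aroylation) ⇐ trione 19.
2. Key step: 19 ⇐ cyclopentane‑fused dienone‑dione 17 by trivalent‑iodine oxidation. C1, an α‑carbonyl carbon, becomes an enolonium (oxyallyl cation) and captures the migrating C8; this C1–C8 bond formation is a ring expansion that creates ring A and the bicyclo[3.3.1] core.
3. 17 ⇐ cyclopentanone 14 + diketene (C5 acylation, then aldol closure of the six‑membered dione ring).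
4. 14 ⇐ enone 9 by asymmetric CuH conjugate reduction/enolate alkylation (sets C7 and C8) and C5 prenylation.
5. 9 ⇐ 2‑methylcyclopentenone via a β‑sulfonyl ketal (homoenolate equivalent) alkylated with geranyl bromide. Ring order: cyclopentane (bought) → fused dione ring (step 6) → expansion to the bridged bicycle (step 7).

Assumption: (R)-p-tol-BINAP is taken to deliver hydride to the enone face of 9 that gives the (3S) ketone; if the sense is opposite, the (S) ligand is used.

Notation: geranyl = (2E)-3,7-dimethylocta-2,6-dien-1-yl; prenyl = 3-methylbut-2-en-1-yl; homoprenyl = 4-methylpent-3-en-1-yl; C1–C9 = bicyclo[3.3.1]nonane numbering of the target (C1 is next to C8).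

**Step 1**
Reactants: 1 2-methylcyclopent-2-en-1-one; 2 sodium benzenesulfinate
Product: 3 2-methyl-3-(phenylsulfonyl)cyclopentan-1-one (racemic)
Conditions: PhSO2Na, AcOH, EtOH–H2O, rt
Reagents that add atoms: sodium benzenesulfinate 2, [Na+].[O-]S(=O)c1ccccc1
Why: Conjugate (sulfa‑Michael) addition of benzenesulfinic acid to the enone gives the β‑sulfonyl ketone that will act as a masked homoenolate; its two stereocentres are erased in step 3.

**Step 2**
Reactants: 3 2-methyl-3-(phenylsulfonyl)cyclopentan-1-one; 4 ethylene glycol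
Product: 5 6-methyl-7-(phenylsulfonyl)-1,4-dioxaspiro[4.4]nonane (racemic)
Conditions: HOCH2CH2OH, TsOH·H2O (cat.), benzene, reflux, Dean–Stark
Reagents that add atoms: ethylene glycol 4, OCCO
Why: Acid‑catalysed ketalisation removes the acidic α‑hydrogens and blocks β‑elimination, so that the sulfone‑bearing carbon can be deprotonated cleanly.

**Step 3**
Reactants: 5 6-methyl-7-(phenylsulfonyl)-1,4-dioxaspiro[4.4]nonane; 6 geranyl bromide
Product: 9 3-geranyl-2-methylcyclopent-2-en-1-one, via alkylated sulfonyl ketal 7 (not isolated), via β-sulfonyl ketone 8 (not isolated)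
Conditions: n-BuLi, THF, −78 °C; 6, −78 → 0 °C; then 1 M HCl, THF, rt; then Et3N, rt
Reagents that add atoms: geranyl bromide 6, CC(C)=CCC/C(C)=C/CBr
Why: The α‑sulfonyl carbanion of 5 is a homoenolate (β‑acyl vinyl anion) equivalent, so the ring β‑carbon, normally electrophilic, attacks the electrophilic CH2 of geranyl bromide by SN2 with the (E)‑alkene intact, after which ketal hydrolysis and E1cB loss of sulfinate restore the enone.

**Step 4**
Reactants: 9 3-geranyl-2-methylcyclopent-2-en-1-one; 10 5-iodo-2-methylpent-2-ene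
Product: 12 (2S,3S)-3-geranyl-2-methyl-2-homoprenylcyclopentan-1-one, via diphenylsilyl enol ether 11 (not isolated)
Conditions: CuCl (5 mol%), NaOt-Bu (5 mol%), (R)-p-tol-BINAP (5 mol%), Ph2SiH2, toluene, 0 °C; then MeLi, THF–HMPA, −78 °C; 10, −78 °C → rt
Reagents that add atoms: 5-iodo-2-methylpent-2-ene 10, CC(C)=CCCI
Why: Ligand‑controlled CuH conjugate reduction (asymmetric 1,4‑hydrosilylation) sets C7 by hydride delivery to one enone face and gives the tetrasubstituted enolate regiospecifically, and enolate alkylation anti to the neighbouring geranyl group then sets the quaternary C8 (homoprenyl trans, methyl cis to geranyl).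

**Step 5**
Reactants: 12 (2S,3S)-3-geranyl-2-methyl-2-homoprenylcyclopentan-1-one; 13 prenyl bromide
Product: 14 5-prenyl derivative of 12 (both C5 epimers)
Conditions: LiN(i-Pr)2, THF, −78 °C; 13, −78 → 0 °C
Reagents that add atoms: prenyl bromide 13, CC(C)=CCBr
Why: Kinetic enolate alkylation at the only enolisable position; the C5 configuration does not matter because C5 is re‑enolised in step 6.

**Step 6**
Reactants: 14 5-prenyl derivative of 12; 15 diketene
Product: 17 2-geranyl-1-methyl-1-homoprenyl-3a-prenyl-1,2,3,3a-tetrahydro-4H-indene-4,6(5H)-dione, via cis-fused aldol adduct 16 (not isolated)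
Conditions: LiN(i-Pr)2, THF, −78 → 0 °C; 15, −78 → −20 °C; then 1 M HCl, THF, rt
Reagents that add atoms: diketene 15, C=C1CC(=O)O1
Why: The tetrasubstituted enolate C‑acylates diketene on the face opposite the C7 geranyl group (this sets the quaternary C5), ring opening releases the methyl‑ketone enolate, which closes onto the C9 ketone by intramolecular aldol addition, and acid dehydrates the tertiary aldol to the dienone (acetoacetylation–aldol annulation).

**Step 7**
Reactants: 17 cyclopentane-fused dienone-dione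
Product: 19 7-geranyl-8-methyl-8-homoprenyl-5-prenylbicyclo[3.3.1]nonane-2,4,9-trione, via phenyliodonium ylide 18 (not isolated)
Conditions: PhI(OAc)2 (1.1 equiv), KOH, MeOH, −10 °C → rt; then 1 M HCl
Reagents that add atoms: methanol (as KOMe; supplies the C9 oxygen), CO
Why: Proposed new method: under standard ylide‑forming conditions the 1,3‑dione of 17 gives phenyliodonium ylide 18, whose enone is now electrophilic enough for methoxide to add at C9; C‑protonation at C3 and loss of PhI from the resulting C1 enolate give an oxyallyl (2‑oxidoallyl) cation, i.e. an enolonium at C1, which is quenched by 1,2‑shift of the electron‑rich quaternary C8 from C9 to C1 (semipinacol type, retention at C8, preferred over the acyl‑bearing C5) while the C9 methyl oxocarbenium is demethylated by methoxide to the ketone, the bridged geometry allowing only one configuration at C1; the closest known reactions are iodonium‑ylide formation from cyclic 1,3‑diones with PhI(OAc)2/KOH/MeOH, trivalent‑iodine‑induced oxidative ring expansions by 1,2‑alkyl shift, and oxyallyl‑cation (quasi‑Favorskii) semipinacol shifts.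

**Step 8**
Reactants: 19 bicyclic trione; 20 dimethyl sulfate
Product: 21 2-methoxy-7-geranyl-8-methyl-8-homoprenyl-5-prenylbicyclo[3.3.1]non-2-ene-4,9-dione
Conditions: Me2SO4, K2CO3, acetone, reflux
Reagents that add atoms: dimethyl sulfate 20, COS(=O)(=O)OC
Why: O‑Alkylation of the potassium enolate of the cyclic 1,3‑dione at the less hindered oxygen (next to the C1–H bridgehead) gives the vinylogous ester needed for the two lithiations.

**Step 9**
Reactants: 21 vinylogous methyl ester; 22 3-methoxybenzoyl chloride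
Product: 23 3-(3-methoxybenzoyl) derivative of 21
Conditions: lithium 2,2,6,6-tetramethylpiperidide, THF, −78 °C; 22, −78 °C
Reagents that add atoms: 3-methoxybenzoyl chloride 22, COc1cccc(c1)C(Cl)=O
Why: Directed vinylic lithiation of the β‑methoxy enone at C3, its most acidic C–H (the hindered bridgehead is slower), followed by C‑acylation with the aroyl chloride.

**Step 10**
Reactants: 23 3-(3-methoxybenzoyl) derivative of 21; 13 prenyl bromide
Product: 24 1-prenyl derivative of 23 (di-O-methyl target)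
Conditions: lithium 2,2,6,6-tetramethylpiperidide, THF, −78 → −40 °C; 13, −78 °C → rt
Reagents that add atoms: prenyl bromide 13, CC(C)=CCBr
Why: With C3 blocked, the C1–H is removed to the bridgehead (vinylogous) enolate and C‑alkylated by prenyl bromide (bridgehead enolate alkylation), the bicyclic framework allowing only one configuration at C1.

**Step 11**
Reactants: 24 di-O-methyl target
Product: 25 CNP0285073.1 (target)
Conditions: NaSEt, DMF, 120 °C; then 1 M HCl
Reagents that add atoms: none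
Why: Thiolate SN2 O‑demethylation cleaves both the vinylogous methyl ester and the aryl methyl ether without touching the acid‑sensitive prenyl‑type alkenes, and acidification gives the enolised triketone.

**Compound list**
1 | 2-methylcyclopent-2-en-1-one | CC1=CCCC1=O | starting material
2 | sodium benzenesulfinate | [Na+].[O-]S(=O)c1ccccc1 | starting material
3 | 2-methyl-3-(phenylsulfonyl)cyclopentan-1-one (racemic, mainly trans) | CC1C(CCC1=O)S(=O)(=O)c1ccccc1 | intermediate
4 | ethylene glycol (ethane-1,2-diol) | OCCO | starting material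
5 | 6-methyl-7-(phenylsulfonyl)-1,4-dioxaspiro[4.4]nonane (racemic) | CC1C(CCC12OCCO2)S(=O)(=O)c1ccccc1 | intermediate
6 | geranyl bromide, (2E)-1-bromo-3,7-dimethylocta-2,6-diene | CC(C)=CCC/C(C)=C/CBr | starting material
7 | 7-geranyl-6-methyl-7-(phenylsulfonyl)-1,4-dioxaspiro[4.4]nonane (not isolated) | CC1C(C/C=C(\C)CCC=C(C)C)(CCC12OCCO2)S(=O)(=O)c1ccccc1 | intermediate
8 | 3-geranyl-2-methyl-3-(phenylsulfonyl)cyclopentan-1-one (not isolated) | CC1C(C/C=C(\C)CCC=C(C)C)(CCC1=O)S(=O)(=O)c1ccccc1 | intermediate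
9 | 3-geranyl-2-methylcyclopent-2-en-1-one | CC1=C(C/C=C(\C)CCC=C(C)C)CCC1=O | intermediate
10 | 5-iodo-2-methylpent-2-ene (homoprenyl iodide) | CC(C)=CCCI | starting material
11 | {[(3S)-3-geranyl-2-methylcyclopent-1-en-1-yl]oxy}diphenylsilane (not isolated) | CC(C)=CCC/C(C)=C/C[C@@H]1CCC(O[SiH](c2ccccc2)c2ccccc2)=C1C | intermediate
12 | (2S,3S)-3-geranyl-2-methyl-2-homoprenylcyclopentan-1-one (methyl cis, homoprenyl trans to geranyl) | CC(C)=CCC/C(C)=C/C[C@@H]1CCC(=O)[C@@]1(C)CCC=C(C)C | intermediate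
13 | prenyl bromide, 1-bromo-3-methylbut-2-ene | CC(C)=CCBr | starting material
14 | 3-geranyl-2-methyl-2-homoprenyl-5-prenylcyclopentan-1-one (C2 and C3 as in 12; both C5 epimers) | CC(C)=CCC/C(C)=C/C[C@@H]1CC(CC=C(C)C)C(=O)[C@@]1(C)CCC=C(C)C | intermediate
15 | diketene, 4-methylideneoxetan-2-one | C=C1CC(=O)O1 | starting material
16 | 2-geranyl-7a-hydroxy-1-methyl-1-homoprenyl-3a-prenylhexahydro-1H-indene-4,6-dione (cis ring fusion; not isolated) | CC(C)=CCC/C(C)=C/C[C@@H]1C[C@@]2(CC=C(C)C)C(=O)CC(=O)C[C@@]2(O)[C@@]1(C)CCC=C(C)C | intermediate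
17 | 2-geranyl-1-methyl-1-homoprenyl-3a-prenyl-1,2,3,3a-tetrahydro-4H-indene-4,6(5H)-dione (1-methyl, 2-geranyl and 3a-prenyl on one face; enolised dione) | CC(C)=CCC/C(C)=C/C[C@@H]1C[C@@]2(CC=C(C)C)C(=O)CC(=O)C=C2[C@@]1(C)CCC=C(C)C | intermediate
18 | phenyliodonium ylide of 17 at the dione CH2 (C3 of the target numbering; not isolated) | CC(C)=CCC/C(C)=C/C[C@@H]1C[C@@]2(CC=C(C)C)C(=O)[C-]([I+]c3ccccc3)C(=O)C=C2[C@@]1(C)CCC=C(C)C | intermediate
19 | 7-geranyl-8-methyl-8-homoprenyl-5-prenylbicyclo[3.3.1]nonane-2,4,9-trione (C1–H; ring stereocentres as in 25: geranyl exo/equatorial and cis to the 5-prenyl, 8-methyl syn to C9) | CC(C)=CCC/C(C)=C/C[C@@H]1C[C@]2(CC=C(C)C)C(=O)[C@@H](C(=O)CC2=O)[C@@]1(C)CCC=C(C)C | intermediate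
20 | dimethyl sulfate | COS(=O)(=O)OC | starting material
21 | 2-methoxy-7-geranyl-8-methyl-8-homoprenyl-5-prenylbicyclo[3.3.1]non-2-ene-4,9-dione (stereocentres as in 19) | CC(C)=CCC/C(C)=C/C[C@@H]1C[C@]2(CC=C(C)C)C(=O)[C@@H](C(OC)=CC2=O)[C@@]1(C)CCC=C(C)C | intermediate
22 | 3-methoxybenzoyl chloride | COc1cccc(c1)C(Cl)=O | starting material
23 | 2-methoxy-3-(3-methoxybenzoyl)-7-geranyl-8-methyl-8-homoprenyl-5-prenylbicyclo[3.3.1]non-2-ene-4,9-dione (stereocentres as in 19) | CC(C)=CCC/C(C)=C/C[C@@H]1C[C@]2(CC=C(C)C)C(=O)[C@@H](C(OC)=C(C(=O)c3cccc(OC)c3)C2=O)[C@@]1(C)CCC=C(C)C | intermediate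
24 | 2-methoxy-3-(3-methoxybenzoyl)-7-geranyl-8-methyl-8-homoprenyl-1,5-diprenylbicyclo[3.3.1]non-2-ene-4,9-dione (stereocentres as in 25) | CC(C)=CCC/C(C)=C/C[C@@H]1C[C@]2(CC=C(C)C)C(=O)[C@@](CC=C(C)C)(C(OC)=C(C(=O)c3cccc(OC)c3)C2=O)[C@@]1(C)CCC=C(C)C | intermediate
25 | CNP0285073.1, (1S,5S,7R,8S)-7-[(2E)-3,7-dimethylocta-2,6-dien-1-yl]-4-hydroxy-3-(3-hydroxybenzoyl)-8-methyl-1,5-bis(3-methylbut-2-en-1-yl)-8-(4-methylpent-3-en-1-yl)bicyclo[3.3.1]non-3-ene-2,9-dione | CC(C)=CCC/C(C)=C/C[C@@H]1C[C@]2(CC=C(C)C)C(=O)[C@@](CC=C(C)C)(C(=O)C(C(=O)c3cccc(O)c3)=C2O)[C@@]1(C)CCC=C(C)C | target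

**Totals**
Total step count: 11. Longest linear sequence: 11 steps (1 → 25).

**Steps most likely to fail, with fallbacks**

Step 4 (CuH reduction of a tetrasubstituted enone, the demanding substrate class for this catalyst, followed by alkylation of a hindered enolate). The fallback sets out from 6 and returns at 12. The asymmetric reduction is moved to a β‑monosubstituted cyclopentenone, where it is well established. Cyclopent-2-en-1-one is taken through the operations of steps 1–3 with 2, 4 and 6. This gives 3-(phenylsulfonyl)cyclopentan-1-one F1, then 7-(phenylsulfonyl)-1,4-dioxaspiro[4.4]nonane F2, then 7-geranyl-7-(phenylsulfonyl)-1,4-dioxaspiro[4.4]nonane F3, then 3-geranyl-3-(phenylsulfonyl)cyclopentan-1-one F4 and finally 3-geranylcyclopent-2-en-1-one F5. Reduction with CuCl/NaOt-Bu/(R)-p-tol-BINAP/Ph2SiH2 gives {[(3S)-3-geranylcyclopent-1-en-1-yl]oxy}diphenylsilane F6, which MeLi and MeI convert in the same flask into (2S,3S)-2-methyl-3-geranylcyclopentan-1-one F7. Equilibrating silylation (Me3SiCl, NaI, Et3N, MeCN) gives the more substituted enol ether [(3S)-3-geranyl-2-methylcyclopent-1-en-1-yl]oxy(trimethyl)silane F8. MeLi followed by 10 then alkylates anti to the geranyl group and gives 12.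

Step 7 (the oxidative ring expansion; possible diversions are methoxylation at C3 or migration of C5). The fallback sets out from 16 and returns at 19. The same C1–C8 bond is made with an α‑bromoketone as the enolonium equivalent. The aldol adduct 16 is isolated by quenching step 6 at −78 °C with acetic acid and omitting the HCl treatment. LiN(i-Pr)2 (3.2 equiv) converts it into its alkoxide–dione dianion, and N‑bromosuccinimide brominates the terminal carbanion to give 7-bromo-2-geranyl-7a-hydroxy-1-methyl-1-homoprenyl-3a-prenylhexahydro-1H-indene-4,6-dione F9. MgBr2·OEt2 then triggers the halohydrin‑type semipinacol shift of C8 from C9 to the bromine‑bearing carbon (magnesium alkoxide push, bromide leaves) and delivers 19.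

Step 10 (SN2 alkylation of a bridgehead enolate flanked by the quaternary C8). The fallback sets out from 23 and returns at 24. The same bridgehead anion is trapped with the small electrophile I2 to give 1-iodo-2-methoxy-3-(3-methoxybenzoyl)-7-geranyl-8-methyl-8-homoprenyl-5-prenylbicyclo[3.3.1]non-2-ene-4,9-dione F10. Radical allylation (allylSnBu3, AIBN, benzene, 80 °C) gives 1-allyl-2-methoxy-3-(3-methoxybenzoyl)-7-geranyl-8-methyl-8-homoprenyl-5-prenylbicyclo[3.3.1]non-2-ene-4,9-dione F11. Cross‑metathesis with 2‑methylbut‑2‑ene (second‑generation Grubbs catalyst, RuCl2(=CHPh)(PCy3)(H2IMes), CH2Cl2, 40 °C) converts the allyl group into prenyl and gives 24.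

**Further compounds**
F1 | step 4 | 3-(phenylsulfonyl)cyclopentan-1-one | O=C1CCC(C1)S(=O)(=O)c1ccccc1
F2 | step 4 | 7-(phenylsulfonyl)-1,4-dioxaspiro[4.4]nonane | O=S(=O)(C1CCC2(C1)OCCO2)c1ccccc1
F3 | step 4 | 7-geranyl-7-(phenylsulfonyl)-1,4-dioxaspiro[4.4]nonane | CC(C)=CCC/C(C)=C/CC1(CCC2(C1)OCCO2)S(=O)(=O)c1ccccc1
F4 | step 4 | 3-geranyl-3-(phenylsulfonyl)cyclopentan-1-one | CC(C)=CCC/C(C)=C/CC1(CCC(=O)C1)S(=O)(=O)c1ccccc1
F5 | step 4 | 3-geranylcyclopent-2-en-1-one | CC(C)=CCC/C(C)=C/CC1=CC(=O)CC1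
F6 | step 4 | {[(3S)-3-geranylcyclopent-1-en-1-yl]oxy}diphenylsilane | CC(C)=CCC/C(C)=C/C[C@@H]1CCC(O[SiH](c2ccccc2)c2ccccc2)=C1
F7 | step 4 | (2S,3S)-2-methyl-3-geranylcyclopentan-1-one | CC(C)=CCC/C(C)=C/C[C@@H]1CCC(=O)[C@H]1C
F8 | step 4 | [(3S)-3-geranyl-2-methylcyclopent-1-en-1-yl]oxy(trimethyl)silane | CC(C)=CCC/C(C)=C/C[C@@H]1CCC(O[Si](C)(C)C)=C1C
F9 | step 7 | 7-bromo-2-geranyl-7a-hydroxy-1-methyl-1-homoprenyl-3a-prenylhexahydro-1H-indene-4,6-dione | CC(C)=CCC/C(C)=C/C[C@@H]1C[C@@]2(CC=C(C)C)C(=O)CC(=O)C(Br)[C@@]2(O)[C@@]1(C)CCC=C(C)C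
F10 | step 10 | 1-iodo-2-methoxy-3-(3-methoxybenzoyl)-7-geranyl-8-methyl-8-homoprenyl-5-prenylbicyclo[3.3.1]non-2-ene-4,9-dione | CC(C)=CCC/C(C)=C/C[C@@H]1C[C@]2(CC=C(C)C)C(=O)[C@@](I)(C(OC)=C(C(=O)c3cccc(OC)c3)C2=O)[C@@]1(C)CCC=C(C)C
F11 | step 10 | 1-allyl-2-methoxy-3-(3-methoxybenzoyl)-7-geranyl-8-methyl-8-homoprenyl-5-prenylbicyclo[3.3.1]non-2-ene-4,9-dione | CC(C)=CCC/C(C)=C/C[C@@H]1C[C@]2(CC=C(C)C)C(=O)[C@@](CC=C)(C(OC)=C(C(=O)c3cccc(OC)c3)C2=O)[C@@]1(C)CCC=C(C)C
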